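**Retrosynthetic overview**
- The last operations are hydrogenolysis of one O–CH2Ph bond and exchange of the counter-ions for H+.
- Both S–O bonds are made in one operation on 7-O-benzylquercetin. Carbodiimide/hydrogen sulfate attacks only OH-3, OH-7 and OH-4' of a flavonol, so with O-7 blocked only O-3 and O-4' react.
- The key disconnection is the C–O bond C7–O–CH2Ph. It is made by one site-selective etherification of unprotected quercetin, and it decides where both sulfates end up.
- No ring is built. Rings A, C and B are bought intact in quercetin.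

Assumption: the target has no stereocentre or stereoaxis, so it is achiral and there is no enantiomer to select; the free bis(hydrogen sulfate) of the SMILES is taken as the final compound, released cold from its salt in the last operation, and the salt is the storage form.

**Step 1**
Reactants: 1 quercetin; 2 benzyl bromide
Product: 5 7-O-benzylquercetin, via sodium quercetin 3',4'-borate 3 (not isolated), via sodium 7-O-benzylquercetin 3',4'-borate 4 (not isolated)
Conditions: H3BO3 (3 equiv), NaHCO3 (4 equiv), DMF–H2O 3:1, N2, rt, 30 min; BnBr (1.15 equiv), 40 °C, 16 h; 1 M HCl to pH 2, filter, recrystallise (EtOH–H2O)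
Reagents that add atoms: benzyl bromide, BrCc1ccccc1
Why: Proposed new method: borate-masked, pKa-gated Williamson etherification of an unprotected flavonol aglycone; boric acid ties the 3',4'-catechol up as the tetrahedral borate 3 (which also stops base-induced autoxidation), the bicarbonate buffer (pH about 8.5) ionises only OH-7 (pKa about 7) among the remaining OH groups, while OH-3 (pKa about 10, hydrogen-bonded to C4=O) and the chelated OH-5 stay protonated, so the only free phenoxide displaces bromide (SN2) and forms the C7–O–CH2Ph bond; the closest known reaction type is borax-protected O-alkylation of catechol-bearing polyphenols such as flavonol 3-O-glycosides, which has not been shown on an aglycone with a free 3-OH.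

**Step 2**
Reactants: 5 7-O-benzylquercetin; 6 tetrabutylammonium hydrogen sulfate
Product: 8 bis(tetrabutylammonium) 7-O-benzylquercetin 3,4'-disulfate, via tetrabutylammonium 7-O-benzylquercetin 3-sulfate 7 (not isolated)
Conditions: Bu4NHSO4 (3 equiv), DCC (10 equiv), pyridine, 4 °C, 24 h, then 25 °C, 72 h; filter, strip pyridine (toluene), Sephadex LH-20 (MeOH)
Reagents that add atoms: tetrabutylammonium hydrogen sulfate, CCCC[N+](CCCC)(CCCC)CCCC.OS(=O)(=O)[O-]
Why: In carbodiimide-mediated sulfation DCC turns hydrogen sulfate into an O-sulfoisourea that hands SO3 to acidic OH groups; it is known to work through flavonols stepwise at O-3, O-7 and O-4' and to leave O-3' and the chelated O-5 alone, so with O-7 benzylated it stops at the 3,4'-disulfate.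

**Step 3**
Reactants: 8 bis(tetrabutylammonium) 7-O-benzylquercetin 3,4'-disulfate
Product: 10 quercetin 3,4'-bissulfate, via bis(tetrabutylammonium) quercetin 3,4'-disulfate 9 (not isolated)
Conditions: H2 (1 atm), 10% Pd/C, MeOH, rt, 3 h; filter; Dowex 50WX8 (H+ form), H2O–MeOH, 0–4 °C; freeze-dry at once
Reagents that add atoms: none
Why: Neutral catalytic hydrogenolysis of an aryl benzyl ether leaves sulfate monoester anions and the tetrasubstituted C2=C3 bond untouched, and strong-acid cation exchange in the cold swaps Bu4N+ for H+ faster than the sulfates hydrolyse.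

**Compound list**
1 | quercetin, 2-(3,4-dihydroxyphenyl)-3,5,7-trihydroxy-4H-chromen-4-one (achiral) | O=c1c(O)c(-c2ccc(O)c(O)c2)oc2cc(O)cc(O)c12 | starting material
2 | benzyl bromide | BrCc1ccccc1 | starting material
3 | sodium quercetin 3',4'-O-(dihydroxyborate), catechol bound as a five-membered tetrahedral borate | [Na+].O=c1c(O)c(-c2ccc3O[B-](O)(O)Oc3c2)oc2cc(O)cc(O)c12 | intermediate
4 | sodium 7-O-benzylquercetin 3',4'-O-(dihydroxyborate) | [Na+].O=c1c(O)c(-c2ccc3O[B-](O)(O)Oc3c2)oc2cc(OCc3ccccc3)cc(O)c12 | intermediate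
5 | 7-O-benzylquercetin, 7-benzyloxy-2-(3,4-dihydroxyphenyl)-3,5-dihydroxy-4H-chromen-4-one | O=c1c(O)c(-c2ccc(O)c(O)c2)oc2cc(OCc3ccccc3)cc(O)c12 | intermediate
6 | tetrabutylammonium hydrogen sulfate | CCCC[N+](CCCC)(CCCC)CCCC.OS(=O)(=O)[O-] | starting material
7 | tetrabutylammonium 7-O-benzylquercetin 3-sulfate | CCCC[N+](CCCC)(CCCC)CCCC.O=c1c(OS(=O)(=O)[O-])c(-c2ccc(O)c(O)c2)oc2cc(OCc3ccccc3)cc(O)c12 | intermediate
8 | bis(tetrabutylammonium) 7-O-benzylquercetin 3,4'-disulfate | CCCC[N+](CCCC)(CCCC)CCCC.CCCC[N+](CCCC)(CCCC)CCCC.O=c1c(OS(=O)(=O)[O-])c(-c2ccc(OS(=O)(=O)[O-])c(O)c2)oc2cc(OCc3ccccc3)cc(O)c12 | intermediate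
9 | bis(tetrabutylammonium) quercetin 3,4'-disulfate | CCCC[N+](CCCC)(CCCC)CCCC.CCCC[N+](CCCC)(CCCC)CCCC.O=c1c(OS(=O)(=O)[O-])c(-c2ccc(OS(=O)(=O)[O-])c(O)c2)oc2cc(O)cc(O)c12 | intermediate
10 | quercetin 3,4'-bissulfate, 5,7-dihydroxy-2-(3-hydroxy-4-sulfooxyphenyl)-4-oxo-4H-chromen-3-yl hydrogen sulfate (achiral) | O=c1c(OS(=O)(=O)O)c(-c2ccc(OS(=O)(=O)O)c(O)c2)oc2cc(O)cc(O)c12 | target

**Total step count:** 3. **Longest linear sequence:** 3.

**Steps most likely to fail**

1. Step 1 (the proposed new step). The risks are 3-O- or 4'-O-benzyl isomers if the borate mask or the pH gate leaks, dibenzylation, and some C-6/C-8 benzylation. The fallback uses known chemistry, sets out from 1 and comes back at 5. Ac2O in pyridine gives quercetin 3,5,7,3',4'-pentaacetate F1. Benzyl chloride, KI and K2CO3 in refluxing dry acetone exchange only the most labile 7-acetate for benzyl and give 7-O-benzylquercetin 3,5,3',4'-tetraacetate F2. Catalytic NaOMe in MeOH under N2, then acid, removes the four acetates and delivers 5.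

2. Step 2. The reaction may stall at the monosulfate 7, or some 3,3'-isomer may form that cannot be separated at the salt stage. The fallback uses protected sulfate diesters instead of direct monoester formation, sets out from 5 and comes back at 10. 2,2,2-Trichloroethyl chlorosulfate (2.1 equiv), Et3N and DMAP in THF at 0 °C give neutral 7-O-benzylquercetin 3,4'-bis(2,2,2-trichloroethyl sulfate) F3, which is freed from regioisomers on silica gel. Pd/C with ammonium formate in MeOH then removes both trichloroethyl groups and the benzyl ether in one operation and gives diammonium quercetin 3,4'-disulfate F4. The cold H+ resin of step 3 converts F4 into 10.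

3. Step 3. Hydrogenolysis may be sluggish because traces of pyridine poison Pd/C for benzyl ethers, or sulfate may be lost if the medium turns acidic before the ether is cleaved. The fallback changes the protecting group and cleaves it without hydrogen, sets out from 1 and comes back at 9. Allyl bromide in place of 2 under the conditions of step 1 gives 7-O-allylquercetin F5. The sulfation of step 2 gives bis(tetrabutylammonium) 7-O-allylquercetin 3,4'-disulfate F6. Pd(PPh3)4 (5 mol%) and morpholine in THF–MeOH at rt transfer the allyl group to the amine under slightly basic conditions and give 9, which goes on to the resin exchange.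

**Further compounds**
F1 | step 1 | quercetin 3,5,7,3',4'-pentaacetate | O=c1c(OC(C)=O)c(-c2ccc(OC(C)=O)c(OC(C)=O)c2)oc2cc(OC(C)=O)cc(OC(C)=O)c12
F2 | step 1 | 7-O-benzylquercetin 3,5,3',4'-tetraacetate | O=c1c(OC(C)=O)c(-c2ccc(OC(C)=O)c(OC(C)=O)c2)oc2cc(OCc3ccccc3)cc(OC(C)=O)c12
F3 | step 2 | 7-O-benzylquercetin 3,4'-bis(2,2,2-trichloroethyl sulfate) | O=c1c(OS(=O)(=O)OCC(Cl)(Cl)Cl)c(-c2ccc(OS(=O)(=O)OCC(Cl)(Cl)Cl)c(O)c2)oc2cc(OCc3ccccc3)cc(O)c12
F4 | step 2 | diammonium quercetin 3,4'-disulfate | [NH4+].[NH4+].O=c1c(OS(=O)(=O)[O-])c(-c2ccc(OS(=O)(=O)[O-])c(O)c2)oc2cc(O)cc(O)c12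
F5 | step 3 | 7-O-allylquercetin | O=c1c(O)c(-c2ccc(O)c(O)c2)oc2cc(OCC=C)cc(O)c12
F6 | step 3 | bis(tetrabutylammonium) 7-O-allylquercetin 3,4'-disulfate | CCCC[N+](CCCC)(CCCC)CCCC.CCCC[N+](CCCC)(CCCC)CCCC.O=c1c(OS(=O)(=O)[O-])c(-c2ccc(OS(=O)(=O)[O-])c(O)c2)oc2cc(OCC=C)cc(O)c12
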